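## Retrosynthetic overview

1. Feature: in ring A the C7 hydroxyl is para to C4a (the carbon bearing C4H2), and O1 sits on C8a, ortho to C4a and meta to C7. This is the pattern a 4-alkyl-p-quinol leaves after it accepts an oxygen nucleophile at a β-carbon and loses its C4a hydroxyl as water.
2. Last disconnections: first the 3'-O-isopropyl ether (BCl3), then O1–C8a. Opening pyran ring C gives a p-quinol that carries the (S)-2-aryl-3-hydroxypropyl chain on C4a.
3. The p-quinol comes from the 4-alkylphenol by singlet-oxygen dearomatisation. The C3–C4 bond and the C3 stereocentre come from an Evans benzylation of the ring-B arylacetyl imide with 4-silyloxybenzyl bromide, followed by reductive removal of the auxiliary.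
4. The ring-B acid comes from 2,3,4-trihydroxybenzaldehyde by O4 prenylation, O3 isopropylation, O2 methylation, aromatic Claisen shift to C5', O4 methylation and one-carbon homologation of the formyl group.
5. Ring order: rings A and B are bought as arenes. Ring C is the only ring made, and it closes while ring A passes through its dearomatised form and back.

Key step: step 16

Remark: the stereodescriptor of the target SMILES is read as (3S). Ar stands for 3-isopropoxy-2,4-dimethoxy-5-(2-methylbut-3-en-2-yl)phenyl, and isoflavan numbering (O1, C2, C3, C4, C4a to C8a, primed for ring B) is also used for open-chain precursors.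

## Route

Step 1
Reactants: 1 2,3,4-trihydroxybenzaldehyde; 2 prenyl bromide (1-bromo-3-methylbut-2-ene)
Product: 3 2,3-dihydroxy-4-(3-methylbut-2-enyloxy)benzaldehyde
Conditions: NaHCO3 (1.2 equiv), 2 (1.0 equiv), DMF, 40 °C, Ar
Reagents that add atoms: none
Why: Williamson ether synthesis under hydrogencarbonate control: only the 4-OH, para to the formyl group and therefore the most acidic, is ionised, the 2-OH being locked in a hydrogen bond to the carbonyl oxygen and the 3-OH being unconjugated, so one equivalent of the allylic bromide should end up on O4.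

Step 2
Reactants: 3 2,3-dihydroxy-4-(3-methylbut-2-enyloxy)benzaldehyde
Product: 5 2-hydroxy-3-isopropoxy-4-(3-methylbut-2-enyloxy)benzaldehyde, via disodium catecholate 4 (not isolated)
Conditions: NaH (2.1 equiv), DMSO, rt, Ar; 2-iodopropane (1.1 equiv), rt; aq HCl work-up
Reagents that add atoms: 2-iodopropane, CC(C)I; sodium hydride, [Na+].[H-] (sodium only in intermediate 4)
Why: Regioselective mono-O-alkylation of a catecholate dianion (Williamson type): in 4 the O3 oxide is not conjugated with the formyl group and is far more nucleophilic than the O2 oxide, which is a sodium-chelated vinylogous carboxylate and responds poorly to a secondary halide.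

Step 3
Reactants: 5 2-hydroxy-3-isopropoxy-4-(3-methylbut-2-enyloxy)benzaldehyde
Product: 6 3-isopropoxy-2-methoxy-4-(3-methylbut-2-enyloxy)benzaldehyde
Conditions: MeI, K2CO3, DMF, rt
Reagents that add atoms: iodomethane, CI
Why: Williamson methylation of the last free, chelated 2-OH, which needs only full deprotonation by carbonate in a dipolar aprotic solvent and a small, reactive electrophile.

Step 4
Reactants: 6 3-isopropoxy-2-methoxy-4-(3-methylbut-2-enyloxy)benzaldehyde
Product: 8 4-hydroxy-3-isopropoxy-2-methoxy-5-(2-methylbut-3-en-2-yl)benzaldehyde, via ortho-dienone 7 (not isolated)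
Conditions: N,N-diethylaniline, 190–200 °C, sealed tube, Ar
Reagents that add atoms: none
Why: Aromatic Claisen rearrangement: the [3,3] shift can only reach C5 because C3 carries the isopropoxy group, it delivers the allyl unit inverted as the 1,1-dimethylallyl group, the formyl group on the para carbon denies a productive follow-up Cope shift, and the basic solvent speeds the tautomerisation of 7 and suppresses acid-induced ring closure of 8.

Step 5
Reactants: 8 4-hydroxy-3-isopropoxy-2-methoxy-5-(2-methylbut-3-en-2-yl)benzaldehyde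
Product: 9 3-isopropoxy-2,4-dimethoxy-5-(2-methylbut-3-en-2-yl)benzaldehyde (ArCHO)
Conditions: MeI, K2CO3, DMF, 40 °C
Reagents that add atoms: iodomethane, CI
Why: Williamson methylation: the 4-OH is flanked by the isopropoxy and the tert-alkyl group but is acidified by the para formyl group and iodomethane is small, and capping it also removes the phenol that could later close on the vinyl group.

Step 6
Reactants: 9 ArCHO
Product: 10 1-Ar-2-methoxyethene (enol ether, E/Z mixture)
Conditions: MeOCH2PPh3Cl, KOt-Bu, THF, 0 °C → rt
Reagents that add atoms: (methoxymethyl)triphenylphosphonium chloride, COC[P+](c1ccccc1)(c1ccccc1)c1ccccc1.[Cl-]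
Why: Wittig olefination with the non-stabilised methoxymethylene ylide adds the missing carbon as an enol ether; the aldehyde has no α-hydrogen, nothing else in 9 reacts with the ylide, and the alkene geometry is irrelevant.

Step 7
Reactants: 10 1-Ar-2-methoxyethene
Product: 12 2-Ar-acetic acid, via arylacetaldehyde 11 (not isolated)
Conditions: 2 M HCl, THF, rt; crude 11: NaClO2, NaH2PO4, 2-methyl-2-butene, t-BuOH/H2O, rt
Reagents that add atoms: water, O; sodium chlorite, [Na+].[O-]Cl=O
Why: Acid hydrolysis of the enol ether followed by Pinnick oxidation of the crude aldehyde; dilute acid at room temperature leaves the monosubstituted alkene and the aryl ethers alone, and 2-methyl-2-butene removes hypochlorous acid before it can chlorinate the electron-rich ring or the vinyl group.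

Step 8
Reactants: 12 2-Ar-acetic acid; 13 (S)-4-benzyl-2-oxazolidinone
Product: 15 (S)-4-benzyl-3-(2-Ar-acetyl)oxazolidin-2-one, via mixed pivalic anhydride 14 (not isolated)
Conditions: PivCl, Et3N, THF, −20 °C; then LiCl, 13, −20 °C → rt
Reagents that add atoms: pivaloyl chloride, CC(C)(C)C(=O)Cl (atoms only in intermediate 14, none in 15)
Why: N-acylation of the oxazolidinone through a mixed anhydride with LiCl/Et3N activation: the nucleophile attacks the unhindered arylacetyl carbonyl of 14 rather than the pivaloyl carbonyl, and no strong base touches the acidic benzylic CH2.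

Step 9
Reactants: 16 4-hydroxybenzaldehyde
Product: 17 4-(tert-butyldimethylsilyloxy)benzaldehyde
Conditions: TBSCl, imidazole, DMF, rt
Reagents that add atoms: tert-butyldimethylsilyl chloride, CC(C)(C)[Si](C)(C)Cl
Why: Imidazole-promoted silylation of the phenol gives a group that survives hydride, cold PBr3 and enolate alkylation and later leaves with fluoride, so no hydrogenolysis is needed, which the vinyl group would not tolerate.

Step 10
Reactants: 17 4-(tert-butyldimethylsilyloxy)benzaldehyde
Product: 18 4-(tert-butyldimethylsilyloxy)benzyl alcohol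
Conditions: NaBH4, MeOH, 0 °C
Reagents that add atoms: none
Why: Borohydride reduction of the aldehyde, to which the aryl silyl ether is inert at 0 °C.

Step 11
Reactants: 18 4-(tert-butyldimethylsilyloxy)benzyl alcohol
Product: 19 4-(tert-butyldimethylsilyloxy)benzyl bromide
Conditions: PBr3 (0.4 equiv), Et2O, 0 °C; used at once
Reagents that add atoms: phosphorus tribromide, BrP(Br)Br
Why: Conversion of a benzylic alcohol into the bromide by PBr3 (bromide displacement on the phosphite ester) under cold, short conditions that keep the silyl ether; the activated bromide is taken on without storage.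

Step 12
Reactants: 15 (S)-4-benzyl-3-(2-Ar-acetyl)oxazolidin-2-one; 19 4-(tert-butyldimethylsilyloxy)benzyl bromide
Product: 21 (S)-4-benzyl-3-{(2S)-2-Ar-3-[4-(tert-butyldimethylsilyloxy)phenyl]propanoyl}oxazolidin-2-one, via sodium Z-enolate 20 (not isolated)
Conditions: NaHMDS (1.1 equiv), THF, −78 °C; then 19 (1.5 equiv), −78 → −30 °C
Reagents that add atoms: sodium hexamethyldisilazide, C[Si](C)(C)[N-][Si](C)(C)C.[Na+] (sodium only in intermediate 20)
Why: Evans asymmetric alkylation: NaHMDS gives the sodium-chelated Z-enolate 20, whose face on the side of the C4 benzyl group of the (S)-auxiliary is shielded, so the benzylic bromide enters from the opposite face, forms C3–C4 and sets the future C3 as (S) (CIP order C=O > Ar > CH2Ar' > H).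

Step 13
Reactants: 21 (S)-4-benzyl-3-{(2S)-2-Ar-3-[4-(tert-butyldimethylsilyloxy)phenyl]propanoyl}oxazolidin-2-one
Product: 22 (2S)-2-Ar-3-[4-(tert-butyldimethylsilyloxy)phenyl]propan-1-ol
Conditions: LiBH4, H2O (1 equiv), Et2O, 0 °C
Reagents that add atoms: none
Why: Reductive cleavage of the imide by lithium borohydride (hydride attack on the exocyclic carbonyl) frees the primary alcohol and the auxiliary at low temperature without a free base, so the benzylic stereocentre is not epimerised and keeps the descriptor (S) (CH2OH > Ar > CH2Ar' > H).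

Step 14
Reactants: 22 (2S)-2-Ar-3-[4-(tert-butyldimethylsilyloxy)phenyl]propan-1-ol
Product: 23 4-[(2S)-2-Ar-3-hydroxypropyl]phenol
Conditions: TBAF, THF, 0 °C
Reagents that add atoms: none
Why: Fluoride-induced cleavage of the aryl silyl ether, driven by the Si–F bond and the good phenoxide leaving group; no other group in 22 responds to fluoride.

Step 15
Reactants: 23 4-[(2S)-2-Ar-3-hydroxypropyl]phenol
Product: 25 4-[(2S)-2-Ar-3-hydroxypropyl]-4-hydroxycyclohexa-2,5-dien-1-one (p-quinol), via p-peroxyquinol 24 (not isolated)
Conditions: Oxone (ca. 8 equiv), NaHCO3, MeCN/H2O, rt; then aq Na2S2O3, rt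
Reagents that add atoms: potassium peroxymonosulfate (active part of Oxone, delivers O2), [K+].[O-]S(=O)(=O)OO
Why: Oxidative dearomatisation of a p-alkylphenol by singlet oxygen (set free when peroxymonosulfate decomposes in hydrogencarbonate buffer): [4+2] addition across C7/C4a and opening gives hydroperoxide 24, which thiosulfate reduces to the p-quinol; as no phenoxenium ion is formed the free C2 hydroxyl cannot spirocyclise onto C4a, and the vinyl group has no allylic hydrogen for an ene reaction.

Step 16
Reactants: 25 4-[(2S)-2-Ar-3-hydroxypropyl]-4-hydroxycyclohexa-2,5-dien-1-one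
Product: 27 (3S)-3-Ar-chroman-7-ol [(3S)-7-hydroxy-3'-isopropoxy-2',4'-dimethoxy-5'-(1,1-dimethylallyl)isoflavan], via cis-fused 4a-hydroxy enone 26 (not isolated)
Conditions: p-TsOH·H2O (20 mol %), 1,2-dichloroethane (0.01 M), rt until 25 is consumed, then 70 °C
Reagents that add atoms: none
Why: Protonation of the dienone carbonyl lets the primary C2 hydroxyl add to the β-carbon C8a in an oxa-Michael addition (6-exo-trig), which forms O1–C8a, closes pyran ring C and gives the necessarily cis-fused 4a-hydroxy enone 26. On warming, 26 enolises towards C8 to a cyclohexa-1,3-dienol that is formally an arene hydrate; its tertiary C4a hydroxyl ionises to a cyclohexadienyl cation (charge on C4a, C6 and C8), H-8a is lost, and water has thus left across C4a–C8a with ring A restored as the free 7-phenol. The closest known reaction types are the sulfonic-acid-catalysed cyclisation of 4-(3-hydroxypropyl)-p-quinols to hydrobenzopyranones and the acid-induced conjugate addition of alcohols, thiols or amines to p-quinols with dehydrative aromatisation to meta-substituted phenols. No stereocentre is created in 27: C4a and C8a of 26 are erased again, the two diastereotopic enone arms and both of their faces converge on one arene, and C3, set in step 12, has no acidic or ionisable bond here. The selectivity that matters is chemoselectivity for O-attack over the 1,2-shift of C4 (dienone–phenol rearrangement) and over C-attack by C6' of ring B; the first is secured by letting the fast six-membered closure consume the free quinol at room temperature with a catalytic sulfonic acid before heat is applied, the second by the poor nucleophilicity of C6', which is meta to both methoxy groups and screened by the neighbouring quaternary carbon. High dilution keeps the product phenol from adding to unreacted dienone, and the acid is too weak and too dilute to protonate the monosubstituted alkene or to cleave the isopropyl ether.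

Step 17
Reactants: 27 (3S)-3-Ar-chroman-7-ol
Product: 28 (3S)-7,3'-dihydroxy-2',4'-dimethoxy-5'-(1,1-dimethylallyl)isoflavan (CNP0305994.1)
Conditions: BCl3 (3 equiv), CH2Cl2, −78 → −10 °C; then H2O
Reagents that add atoms: none
Why: Lewis-acid dealkylation of an aryl isopropyl ether: all three ring-B ether oxygens can bind boron, but only the O–CH(CH3)2 bond can break by the fast, carbocation-like attack of chloride, so at low temperature the two methyl ethers, the chroman ether, the vinyl group (simple alkenes do not add BCl3 under these conditions) and C3 should stay as they are, one equivalent of reagent being held by the 7-OH until the quench.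

## Compound list

1 | 2,3,4-trihydroxybenzaldehyde | O=Cc1ccc(O)c(O)c1O | starting material
2 | prenyl bromide | CC(C)=CCBr | starting material
3 | 2,3-dihydroxy-4-(3-methylbut-2-enyloxy)benzaldehyde | O=Cc1ccc(OCC=C(C)C)c(O)c1O | intermediate
4 | disodium 2,3-catecholate of 3 (not isolated) | [Na+].[Na+].O=Cc1ccc(OCC=C(C)C)c([O-])c1[O-] | intermediate
5 | 2-hydroxy-3-isopropoxy-4-(3-methylbut-2-enyloxy)benzaldehyde | O=Cc1ccc(OCC=C(C)C)c(OC(C)C)c1O | intermediate
6 | 3-isopropoxy-2-methoxy-4-(3-methylbut-2-enyloxy)benzaldehyde | O=Cc1ccc(OCC=C(C)C)c(OC(C)C)c1OC | intermediate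
7 | 3-isopropoxy-2-methoxy-5-(2-methylbut-3-en-2-yl)-4-oxocyclohexa-1(6),2-diene-1-carbaldehyde (ortho-dienone, racemic, not isolated) | O=CC1=CC(C(C)(C)C=C)C(=O)C(OC(C)C)=C1OC | intermediate
8 | 4-hydroxy-3-isopropoxy-2-methoxy-5-(2-methylbut-3-en-2-yl)benzaldehyde | O=Cc1cc(C(C)(C)C=C)c(O)c(OC(C)C)c1OC | intermediate
9 | 3-isopropoxy-2,4-dimethoxy-5-(2-methylbut-3-en-2-yl)benzaldehyde | O=Cc1cc(C(C)(C)C=C)c(OC)c(OC(C)C)c1OC | intermediate
10 | 1-Ar-2-methoxyethene (E/Z mixture) | COC=Cc1cc(C(C)(C)C=C)c(OC)c(OC(C)C)c1OC | intermediate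
11 | 2-Ar-acetaldehyde (not isolated) | O=CCc1cc(C(C)(C)C=C)c(OC)c(OC(C)C)c1OC | intermediate
12 | 2-Ar-acetic acid | O=C(O)Cc1cc(C(C)(C)C=C)c(OC)c(OC(C)C)c1OC | intermediate
13 | (S)-4-benzyl-2-oxazolidinone | O=C1N[C@@H](Cc2ccccc2)CO1 | starting material
14 | 2-Ar-acetic pivalic anhydride (not isolated) | CC(C)(C)C(=O)OC(=O)Cc1cc(C(C)(C)C=C)c(OC)c(OC(C)C)c1OC | intermediate
15 | (S)-4-benzyl-3-(2-Ar-acetyl)oxazolidin-2-one | O=C(Cc1cc(C(C)(C)C=C)c(OC)c(OC(C)C)c1OC)N1[C@@H](Cc2ccccc2)COC1=O | intermediate
16 | 4-hydroxybenzaldehyde | O=Cc1ccc(O)cc1 | starting material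
17 | 4-(tert-butyldimethylsilyloxy)benzaldehyde | O=Cc1ccc(O[Si](C)(C)C(C)(C)C)cc1 | intermediate
18 | 4-(tert-butyldimethylsilyloxy)benzyl alcohol | OCc1ccc(O[Si](C)(C)C(C)(C)C)cc1 | intermediate
19 | 4-(tert-butyldimethylsilyloxy)benzyl bromide | BrCc1ccc(O[Si](C)(C)C(C)(C)C)cc1 | intermediate
20 | sodium Z-enolate of 15 (not isolated) | [Na+].[O-]/C(=C\c1cc(C(C)(C)C=C)c(OC)c(OC(C)C)c1OC)N1[C@@H](Cc2ccccc2)COC1=O | intermediate
21 | (S)-4-benzyl-3-{(2S)-2-Ar-3-[4-(tert-butyldimethylsilyloxy)phenyl]propanoyl}oxazolidin-2-one | C=CC(C)(C)c1cc([C@@H](C(=O)N2[C@@H](Cc3ccccc3)COC2=O)Cc2ccc(O[Si](C)(C)C(C)(C)C)cc2)c(OC)c(OC(C)C)c1OC | intermediate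
22 | (2S)-2-Ar-3-[4-(tert-butyldimethylsilyloxy)phenyl]propan-1-ol | C=CC(C)(C)c1cc([C@@H](CO)Cc2ccc(O[Si](C)(C)C(C)(C)C)cc2)c(OC)c(OC(C)C)c1OC | intermediate
23 | 4-[(2S)-2-Ar-3-hydroxypropyl]phenol | C=CC(C)(C)c1cc([C@@H](CO)Cc2ccc(O)cc2)c(OC)c(OC(C)C)c1OC | intermediate
24 | 4-[(2S)-2-Ar-3-hydroxypropyl]-4-hydroperoxycyclohexa-2,5-dien-1-one (not isolated) | C=CC(C)(C)c1cc([C@@H](CO)CC2(OO)C=CC(=O)C=C2)c(OC)c(OC(C)C)c1OC | intermediate
25 | 4-[(2S)-2-Ar-3-hydroxypropyl]-4-hydroxycyclohexa-2,5-dien-1-one (key-step precursor) | C=CC(C)(C)c1cc([C@@H](CO)CC2(O)C=CC(=O)C=C2)c(OC)c(OC(C)C)c1OC | intermediate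
26 | (3S)-3-Ar-4a-hydroxy-2,3,4,4a,8,8a-hexahydro-7H-chromen-7-one (cis-fused, both C4a/C8a diastereomers, not isolated) | C=CC(C)(C)c1cc([C@H]2COC3CC(=O)C=CC3(O)C2)c(OC)c(OC(C)C)c1OC | intermediate
27 | (3S)-3-Ar-chroman-7-ol (key-step product) | C=CC(C)(C)c1cc([C@H]2COc3cc(O)ccc3C2)c(OC)c(OC(C)C)c1OC | intermediate
28 | (3S)-7,3'-dihydroxy-2',4'-dimethoxy-5'-(1,1-dimethylallyl)isoflavan | C=CC(C)(C)c1cc([C@H]2COc3cc(O)ccc3C2)c(OC)c(O)c1OC | target

## Step count and risks

Total step count: 17. Longest linear sequence: 14 steps (steps 1–8 and 12–17). Steps 9–11 form the side branch.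

Steps most likely to fail:

**1. Step 16.**
- What may go wrong:
  - The sequence may stall after the oxa-Michael addition because enolisation and ionisation at C4a are slow.
  - More forcing acid may reverse the addition and open the way to the 1,2-shift of C4 (dienone–phenol rearrangement).
  - It may also allow Friedel–Crafts capture of the dienone by ring B or by the product phenol, or acid-induced isomerisation or loss of the 1,1-dimethylallyl group.
- Fallback: this gives up the dearomatisation and closes ring C by a phenol etherification. It sets out from 15 and comes back at 27. Commercial 2,4-dihydroxybenzaldehyde is bis-silylated (TBSCl, imidazole, DMF) to 2,4-bis(tert-butyldimethylsilyloxy)benzaldehyde F1. This is reduced (NaBH4, MeOH) to 2,4-bis(tert-butyldimethylsilyloxy)benzyl alcohol F2 and brominated (PBr3, Et2O, 0 °C) to 2,4-bis(tert-butyldimethylsilyloxy)benzyl bromide F3. Enolate 20, made from 15 as in step 12, is alkylated with F3 to the (S,S)-imide F4. LiBH4 frees the (S)-alcohol F5, and TBAF removes both silyl groups to give the resorcinol alcohol F6. An intramolecular Mitsunobu etherification (PPh3, DIAD, THF, 0 °C, dilute) then joins the ortho phenol oxygen to C2 and gives 27. C3 is not involved in that closure.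

**2. Step 15.**
- What may go wrong: the large excess of peroxymonosulfate may over-oxidise the electron-rich ring B or slowly epoxidise the vinyl group. Conversion of the phenol may be incomplete if singlet oxygen is quenched unproductively.
- Fallback: this replaces external oxygen transfer by an iodine(III) dearomatisation with water as nucleophile, which requires masking the C2 hydroxyl. It sets out from 22 and comes back at 25. Alcohol 22 is acetylated (Ac2O, pyridine, DMAP) to the silyl ether acetate F7 and desilylated (TBAF, AcOH, THF) to the phenol acetate F8. F8 is oxidised with PhI(OAc)2 in MeCN/H2O at 0 °C to the p-quinol acetate F9. Here the acetate prevents spiro-ether formation at C4a. Brief methanolysis (K2CO3, MeOH, 0 °C, pH 7 quench) gives 25. Any material that has already cyclised to 26 is simply carried into step 16.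

**3. Step 4.**
- What may go wrong: the prenyl ether may fragment thermally before rearrangement. The product may undergo secondary reactions at the required temperature, namely closure of the new phenol on the vinyl group or abnormal Claisen isomerisation of the side chain.
- Fallback: this forms the C5'–quaternary-carbon bond by cross-coupling instead of a sigmatropic shift. It sets out from 1 and comes back at 10. Compound 1 is methylated on O4 (MeI, Li2CO3, DMF) to 2,3-dihydroxy-4-methoxybenzaldehyde F10. F10 is isopropylated through its dianion as in step 2 to 2-hydroxy-3-isopropoxy-4-methoxybenzaldehyde F11, then methylated as in step 3 to 3-isopropoxy-2,4-dimethoxybenzaldehyde F12. NBS in MeCN brominates C5 (para to the 2-methoxy, ortho to the 4-methoxy, meta to the formyl group) to give 5-bromo-3-isopropoxy-2,4-dimethoxybenzaldehyde F13. The Wittig reaction of step 6 gives the bromo enol ether F14. A γ-selective Suzuki–Miyaura coupling with 3-methylbut-2-enylboronic acid pinacol ester (Pd(0), bulky biarylphosphine chosen for branched selectivity, K3PO4, THF/H2O, 40 °C) then gives 10.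

## Further compounds

F1 | step 16 | 2,4-bis(tert-butyldimethylsilyloxy)benzaldehyde | O=Cc1ccc(O[Si](C)(C)C(C)(C)C)cc1O[Si](C)(C)C(C)(C)C
F2 | step 16 | 2,4-bis(tert-butyldimethylsilyloxy)benzyl alcohol | OCc1ccc(O[Si](C)(C)C(C)(C)C)cc1O[Si](C)(C)C(C)(C)C
F3 | step 16 | 2,4-bis(tert-butyldimethylsilyloxy)benzyl bromide | BrCc1ccc(O[Si](C)(C)C(C)(C)C)cc1O[Si](C)(C)C(C)(C)C
F4 | step 16 | (S)-4-benzyl-3-{(2S)-2-Ar-3-[2,4-bis(tert-butyldimethylsilyloxy)phenyl]propanoyl}oxazolidin-2-one | C=CC(C)(C)c1cc([C@@H](C(=O)N2[C@@H](Cc3ccccc3)COC2=O)Cc2ccc(O[Si](C)(C)C(C)(C)C)cc2O[Si](C)(C)C(C)(C)C)c(OC)c(OC(C)C)c1OC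
F5 | step 16 | (2S)-2-Ar-3-[2,4-bis(tert-butyldimethylsilyloxy)phenyl]propan-1-ol | C=CC(C)(C)c1cc([C@@H](CO)Cc2ccc(O[Si](C)(C)C(C)(C)C)cc2O[Si](C)(C)C(C)(C)C)c(OC)c(OC(C)C)c1OC
F6 | step 16 | 4-[(2S)-2-Ar-3-hydroxypropyl]benzene-1,3-diol | C=CC(C)(C)c1cc([C@@H](CO)Cc2ccc(O)cc2O)c(OC)c(OC(C)C)c1OC
F7 | step 15 | (2S)-2-Ar-3-[4-(tert-butyldimethylsilyloxy)phenyl]propyl acetate | C=CC(C)(C)c1cc([C@@H](COC(C)=O)Cc2ccc(O[Si](C)(C)C(C)(C)C)cc2)c(OC)c(OC(C)C)c1OC
F8 | step 15 | (2S)-2-Ar-3-(4-hydroxyphenyl)propyl acetate | C=CC(C)(C)c1cc([C@@H](COC(C)=O)Cc2ccc(O)cc2)c(OC)c(OC(C)C)c1OC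
F9 | step 15 | (2S)-2-Ar-3-(1-hydroxy-4-oxocyclohexa-2,5-dien-1-yl)propyl acetate | C=CC(C)(C)c1cc([C@@H](COC(C)=O)CC2(O)C=CC(=O)C=C2)c(OC)c(OC(C)C)c1OC
F10 | step 4 | 2,3-dihydroxy-4-methoxybenzaldehyde | O=Cc1ccc(OC)c(O)c1O
F11 | step 4 | 2-hydroxy-3-isopropoxy-4-methoxybenzaldehyde | O=Cc1ccc(OC)c(OC(C)C)c1O
F12 | step 4 | 3-isopropoxy-2,4-dimethoxybenzaldehyde | O=Cc1ccc(OC)c(OC(C)C)c1OC
F13 | step 4 | 5-bromo-3-isopropoxy-2,4-dimethoxybenzaldehyde | O=Cc1cc(Br)c(OC)c(OC(C)C)c1OC
F14 | step 4 | 1-(5-bromo-3-isopropoxy-2,4-dimethoxyphenyl)-2-methoxyethene (E/Z mixture) | COC=Cc1cc(Br)c(OC)c(OC(C)C)c1OC
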